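The target is cut at the C7'–ring B bond (B-alkyl Suzuki–Miyaura coupling) into a ring B/ring C aryl bromide built from (R)-lactate and a ring A west chain carrying boron on C7'. The key step exploits the C7–C8–C8'–C7' chain between rings A and B, which is unfunctionalised and whose only features are the neighbouring CH(CH3) carbons C8 and C8'. One telescoped operation extends a benzylic boronic ester by two reagent-controlled CH(CH3) units and one CH2, forming C7–C8, C8–C8' and C8'–C7' and setting 8S and 8'R. The precursor is the O-benzylated ring A benzyl pinacol boronate; the carbenoid is ethyl 2,4,6-triisopropylbenzoate lithiated under (+)-sparteine.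

Key step: step 4

Remark: ring A is the aryl ring on C7, ring B the one on C7' and ring C the one on C7''. s-BuLi/(−)-sparteine removes the pro-S proton of an O-ethyl benzoate and the later 1,2-shift inverts that carbon, so 8S and 8'R both call for (+)-sparteine, which is taken to be commercially available.

Step 1
Reactants: 1 4-(benzyloxy)-3-methoxybenzyl alcohol
Product: 2 4-(benzyloxy)-3-methoxybenzyl bromide
Conditions: PBr3, Et2O, 0 °C; used crude
Reagents that add atoms: phosphorus tribromide, BrP(Br)Br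
Why: Nucleophilic substitution of an activated primary benzylic alcohol by bromide via its phosphite ester, under which the aryl benzyl ether is stable at 0 °C.

Step 2
Reactants: 2 4-(benzyloxy)-3-methoxybenzyl bromide; 3 bis(pinacolato)diboron
Product: 4 2-[4-(benzyloxy)-3-methoxybenzyl]-4,4,5,5-tetramethyl-1,3,2-dioxaborolane
Conditions: Pd(dba)2, P(4-MeOC6H4)3, KOAc, toluene, 50 °C
Reagents that add atoms: none
Why: Miyaura borylation of a benzylic halide, in which oxidative addition, acetate-assisted transmetalation with the diboron and reductive elimination should give the benzylic pinacol boronate under conditions too mild to touch the ethers.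

Step 3
Reactants: 5 2,4,6-triisopropylbenzoic acid
Product: 6 ethyl 2,4,6-triisopropylbenzoate
Conditions: EtI, K2CO3, DMF, 50 °C
Reagents that add atoms: iodoethane, CCI
Why: O-alkylation of the carboxylate (SN2 at the ethyl carbon) bypasses the shielded carbonyl carbon that makes acid-catalysed esterification of this acid slow.

Step 4
Reactants: 4 2-[4-(benzyloxy)-3-methoxybenzyl]-4,4,5,5-tetramethyl-1,3,2-dioxaborolane; 6 ethyl 2,4,6-triisopropylbenzoate (two portions); 7 bromochloromethane
Product: 12 2-[(2R,3S)-4-(4-benzyloxy-3-methoxyphenyl)-2,3-dimethylbutyl]-4,4,5,5-tetramethyl-1,3,2-dioxaborolane, via lithiated benzoate 8 (not isolated), via first secondary boronic ester 9 (not isolated), via second secondary boronic ester 10 (not isolated), via chloromethyllithium 11 (not isolated)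
Conditions: 6 (1.4 equiv), (+)-sparteine, s-BuLi (1.3 equiv), Et2O, −78 °C, 5 h; then 4, −78 °C, 1 h → 35 °C; filtration through silica, crude 9 taken on; same cycle again on crude 9; then 7, n-BuLi, Et2O, −78 °C → rt
Reagents that add atoms: none
Why: s-BuLi/(+)-sparteine removes the pro-R α-proton of 6 to give the configurationally stable (R)-carbenoid 8, which adds to the boron of 4 with retention to give a boronate complex, and on warming the benzylic carbon shifts from boron to carbon anti to the departing triisopropylbenzoate, inverting the carbenoid carbon, which becomes C8 of 9. An identical second cycle with a fresh portion of 8 forms C8–C8' (C8 migrating with retention) to give 10, and chloromethyllithium 11, made from 7 by bromine–lithium exchange, then inserts C7' by the same addition–migration sequence. The closest known reaction type is the iterative reagent-controlled lithiation–borylation of pinacol boronic esters with sparteine-ligated α-lithioethyl triisopropylbenzoates, established for runs of contiguous methyl-bearing carbons, followed by a Matteson homologation with LiCH2Cl. No ring is closed. C8 (S) and C8' (R) are each fixed by the R configuration of the carbenoid alone and not by the neighbouring centre, so using the same sparteine enantiomer twice should give the anti, meso-like pair, and any minor carbenoid enantiomer is expected to appear as the syn diastereomer rather than as the enantiomer of 12. The step needs exactly one insertion per cycle: boronate formation is complete at −78 °C before any migration starts, surplus carbenoid decomposes on warming before the new boronic ester is released, and the slight deficit of alkyllithium leaves none free to attack boron or the benzyl ether.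

Step 5
Reactants: 13 4-bromo-2,6-dimethoxyphenol; 14 methyl (R)-lactate
Product: 15 methyl (2S)-2-(4-bromo-2,6-dimethoxyphenoxy)propanoate
Conditions: PPh3, DIAD, THF, 0 °C → rt
Reagents that add atoms: none
Why: Mitsunobu etherification, in which the phenoxide displaces the alkoxyphosphonium group by SN2 with inversion of the lactate carbon and thereby sets C8'' as S.

Step 6
Reactants: 15 methyl (2S)-2-(4-bromo-2,6-dimethoxyphenoxy)propanoate
Product: 16 (2S)-2-(4-bromo-2,6-dimethoxyphenoxy)-N-methoxy-N-methylpropanamide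
Conditions: MeNH(OMe)·HCl, i-PrMgCl, THF, −20 → 0 °C
Reagents that add atoms: N,O-dimethylhydroxylamine hydrochloride, CNOC.Cl
Why: Weinreb amide formation by aminolysis of the ester with the magnesium amide, fast enough at low temperature to leave both C8'' and the electron-rich aryl bromide untouched.

Step 7
Reactants: 16 (2S)-2-(4-bromo-2,6-dimethoxyphenoxy)-N-methoxy-N-methylpropanamide; 17 1-(benzyloxy)-4-bromo-2-methoxybenzene
Product: 19 (2S)-1-[4-(benzyloxy)-3-methoxyphenyl]-2-(4-bromo-2,6-dimethoxyphenoxy)propan-1-one, via arylmagnesium bromide 18 (not isolated)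
Conditions: 17, Mg, THF, rt; then 16, THF, 0 °C; cold aq. NH4Cl
Reagents that add atoms: none
Why: Weinreb ketone synthesis, in which the chelated tetrahedral adduct stops at mono-addition and masks the ketone until the cold quench, so the α-aryloxy centre is not exposed to base as an enolisable ketone.

Step 8
Reactants: 19 (2S)-1-[4-(benzyloxy)-3-methoxyphenyl]-2-(4-bromo-2,6-dimethoxyphenoxy)propan-1-one
Product: 20 (1S,2S)-1-[4-(benzyloxy)-3-methoxyphenyl]-2-(4-bromo-2,6-dimethoxyphenoxy)propan-1-ol
Conditions: LiBH(s-Bu)3, THF, −78 °C; aq. NH4Cl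
Reagents that add atoms: none
Why: Felkin–Anh-controlled ketone reduction, in which the bulky non-chelating hydride attacks anti to the C8''–OAr bond and past the small hydrogen, which should give the threo alcohol with C7'' as S.

Step 9
Reactants: 20 (1S,2S)-1-[4-(benzyloxy)-3-methoxyphenyl]-2-(4-bromo-2,6-dimethoxyphenoxy)propan-1-ol
Product: 21 [(1S,2S)-1-[4-(benzyloxy)-3-methoxyphenyl]-2-(4-bromo-2,6-dimethoxyphenoxy)propoxy](tert-butyl)dimethylsilane
Conditions: TBSOTf, 2,6-lutidine, CH2Cl2, 0 °C
Reagents that add atoms: tert-butyldimethylsilyl trifluoromethanesulfonate, CC(C)(C)[Si](C)(C)OS(=O)(=O)C(F)(F)F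
Why: O-silylation with the reactive silyl triflate caps the hindered benzylic alcohol without touching either stereocentre, so no free carbinol is exposed to the palladium coupling.

Step 10
Reactants: 12 2-[(2R,3S)-4-(4-benzyloxy-3-methoxyphenyl)-2,3-dimethylbutyl]-4,4,5,5-tetramethyl-1,3,2-dioxaborolane; 21 [(1S,2S)-1-[4-(benzyloxy)-3-methoxyphenyl]-2-(4-bromo-2,6-dimethoxyphenoxy)propoxy](tert-butyl)dimethylsilane
Product: 22 (7''S,8S,8'R,8''S)-4,4''-bis(benzyloxy)-7''-(tert-butyldimethylsilyloxy)-3,3',3'',5'-tetramethoxy-4',8''-oxy-8,8'-sesquineolignan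
Conditions: Pd(OAc)2, RuPhos, KOH, THF/H2O (10:1), 70 °C
Reagents that add atoms: none
Why: B-alkyl Suzuki–Miyaura coupling, in which oxidative addition of the unhindered aryl bromide, hydroxide-assisted transmetalation of the primary alkyl boronate and reductive elimination (favoured over β-hydride elimination by the bulky electron-rich phosphine) join C7' to ring B while C8' stays untouched because boron sits on the CH2 carbon.

Step 11
Reactants: 22 (7''S,8S,8'R,8''S)-4,4''-bis(benzyloxy)-7''-(tert-butyldimethylsilyloxy)-3,3',3'',5'-tetramethoxy-4',8''-oxy-8,8'-sesquineolignan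
Product: 23 (7''S,8S,8'R,8''S)-4,4''-bis(benzyloxy)-3,3',3'',5'-tetramethoxy-4',8''-oxy-8,8'-sesquineolignan-7''-ol
Conditions: Bu4NF, THF, 0 °C → rt
Reagents that add atoms: none
Why: Fluoride-induced silyl ether cleavage, driven by the strong Si–F bond, frees the C7'' hydroxyl while the phenols are still benzylated and no stereocentre is involved.

Step 12
Reactants: 23 (7''S,8S,8'R,8''S)-4,4''-bis(benzyloxy)-3,3',3'',5'-tetramethoxy-4',8''-oxy-8,8'-sesquineolignan-7''-ol
Product: 24 (+)-(7''S,8S,8'R,8''S)-4,4''-dihydroxy-3,3',3'',5'-tetramethoxy-4',8''-oxy-8,8'-sesquineolignan-7''-ol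
Conditions: H2 (1 atm), Pd/C (10% Pd on carbon), EtOAc, rt
Reagents that add atoms: none
Why: Catalytic hydrogenolysis of the two aryl benzyl ethers, which under neutral conditions at one atmosphere are cleaved faster than the secondary benzylic C7''–OH bond, so the reaction is stopped after uptake of two equivalents of hydrogen.

Compound list
1 | 4-(benzyloxy)-3-methoxybenzyl alcohol | COc1cc(CO)ccc1OCc1ccccc1 | starting material
2 | 4-(benzyloxy)-3-methoxybenzyl bromide | COc1cc(CBr)ccc1OCc1ccccc1 | intermediate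
3 | bis(pinacolato)diboron | CC1(C)OB(OC1(C)C)B1OC(C)(C)C(C)(C)O1 | starting material
4 | 2-[4-(benzyloxy)-3-methoxybenzyl]-4,4,5,5-tetramethyl-1,3,2-dioxaborolane | COc1cc(CB2OC(C)(C)C(C)(C)O2)ccc1OCc1ccccc1 | intermediate
5 | 2,4,6-triisopropylbenzoic acid | CC(C)c1cc(C(C)C)c(C(=O)O)c(C(C)C)c1 | starting material
6 | ethyl 2,4,6-triisopropylbenzoate | CCOC(=O)c1c(C(C)C)cc(C(C)C)cc1C(C)C | intermediate
7 | bromochloromethane | ClCBr | starting material
8 | (R)-1-lithioethyl 2,4,6-triisopropylbenzoate (formed as its (+)-sparteine complex) | C[C@@H]([Li])OC(=O)c1c(C(C)C)cc(C(C)C)cc1C(C)C | intermediate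
9 | 2-[(2S)-1-(4-benzyloxy-3-methoxyphenyl)propan-2-yl]-4,4,5,5-tetramethyl-1,3,2-dioxaborolane | COc1cc(C[C@H](C)B2OC(C)(C)C(C)(C)O2)ccc1OCc1ccccc1 | intermediate
10 | 2-[(2S,3S)-4-(4-benzyloxy-3-methoxyphenyl)-3-methylbutan-2-yl]-4,4,5,5-tetramethyl-1,3,2-dioxaborolane | COc1cc(C[C@H](C)[C@H](C)B2OC(C)(C)C(C)(C)O2)ccc1OCc1ccccc1 | intermediate
11 | chloromethyllithium | [Li]CCl | intermediate
12 | 2-[(2R,3S)-4-(4-benzyloxy-3-methoxyphenyl)-2,3-dimethylbutyl]-4,4,5,5-tetramethyl-1,3,2-dioxaborolane | COc1cc(C[C@H](C)[C@H](C)CB2OC(C)(C)C(C)(C)O2)ccc1OCc1ccccc1 | intermediate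
13 | 4-bromo-2,6-dimethoxyphenol | COc1cc(Br)cc(OC)c1O | starting material
14 | methyl (R)-lactate | C[C@@H](O)C(=O)OC | starting material
15 | methyl (2S)-2-(4-bromo-2,6-dimethoxyphenoxy)propanoate | C[C@H](Oc1c(OC)cc(Br)cc1OC)C(=O)OC | intermediate
16 | (2S)-2-(4-bromo-2,6-dimethoxyphenoxy)-N-methoxy-N-methylpropanamide | C[C@H](Oc1c(OC)cc(Br)cc1OC)C(=O)N(C)OC | intermediate
17 | 1-(benzyloxy)-4-bromo-2-methoxybenzene | COc1cc(Br)ccc1OCc1ccccc1 | starting material
18 | [4-(benzyloxy)-3-methoxyphenyl]magnesium bromide | COc1cc([Mg]Br)ccc1OCc1ccccc1 | intermediate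
19 | (2S)-1-[4-(benzyloxy)-3-methoxyphenyl]-2-(4-bromo-2,6-dimethoxyphenoxy)propan-1-one | C[C@H](Oc1c(OC)cc(Br)cc1OC)C(=O)c1ccc(OCc2ccccc2)c(OC)c1 | intermediate
20 | (1S,2S)-1-[4-(benzyloxy)-3-methoxyphenyl]-2-(4-bromo-2,6-dimethoxyphenoxy)propan-1-ol | C[C@H](Oc1c(OC)cc(Br)cc1OC)[C@@H](O)c1ccc(OCc2ccccc2)c(OC)c1 | intermediate
21 | [(1S,2S)-1-[4-(benzyloxy)-3-methoxyphenyl]-2-(4-bromo-2,6-dimethoxyphenoxy)propoxy](tert-butyl)dimethylsilane | C[C@H](Oc1c(OC)cc(Br)cc1OC)[C@@H](O[Si](C)(C)C(C)(C)C)c1ccc(OCc2ccccc2)c(OC)c1 | intermediate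
22 | (7''S,8S,8'R,8''S)-4,4''-bis(benzyloxy)-7''-(tert-butyldimethylsilyloxy)-3,3',3'',5'-tetramethoxy-4',8''-oxy-8,8'-sesquineolignan | COc1cc(C[C@H](C)[C@H](C)Cc2cc(OC)c(O[C@@H](C)[C@@H](O[Si](C)(C)C(C)(C)C)c3ccc(OCc4ccccc4)c(OC)c3)c(OC)c2)ccc1OCc1ccccc1 | intermediate
23 | (7''S,8S,8'R,8''S)-4,4''-bis(benzyloxy)-3,3',3'',5'-tetramethoxy-4',8''-oxy-8,8'-sesquineolignan-7''-ol | COc1cc(C[C@H](C)[C@H](C)Cc2cc(OC)c(O[C@@H](C)[C@@H](O)c3ccc(OCc4ccccc4)c(OC)c3)c(OC)c2)ccc1OCc1ccccc1 | intermediate
24 | (+)-(7''S,8S,8'R,8''S)-4,4''-dihydroxy-3,3',3'',5'-tetramethoxy-4',8''-oxy-8,8'-sesquineolignan-7''-ol | COc1cc(C[C@H](C)[C@H](C)Cc2cc(OC)c(O[C@@H](C)[C@@H](O)c3ccc(O)c(OC)c3)c(OC)c2)ccc1O | target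

Total step count: 12. Longest linear sequence: 8 steps (13 → 15 → 16 → 19 → 20 → 21 → 22 → 23 → 24; steps 5 to 12).

Steps most likely to fail

1. Step 4. Boronate formation or the 1,2-shift may be incomplete at the hindered secondary boronic ester 9 in the second cycle, so that under-homologated material is carried into the CH2 insertion; imperfect discrimination of the two α-protons in the sparteine-mediated lithiation would show up as the syn diastereomer. The fallback sets out from 4 and returns at 22, and replaces reagent control by control from a chiral diol on boron (Matteson α-chloro boronic ester chemistry). Diethanolamine in Et2O should precipitate 2-[4-(benzyloxy)-3-methoxybenzyl]-1,3,6,2-dioxazaborocane F1, which with (1R,2R)-1,2-dicyclohexylethane-1,2-diol and aq. HCl/Et2O should give (4R,5R)-2-[4-(benzyloxy)-3-methoxybenzyl]-4,5-dicyclohexyl-1,3,2-dioxaborolane F2. LiCHCl2 (CH2Cl2, n-BuLi, THF, −100 °C) followed by ZnCl2 should insert a chloromethine under control of the diol to give (4R,5R)-2-[(1S)-2-(4-benzyloxy-3-methoxyphenyl)-1-chloroethyl]-4,5-dicyclohexyl-1,3,2-dioxaborolane F3. MeMgBr then replaces chloride with inversion to give (4R,5R)-2-[(2S)-1-(4-benzyloxy-3-methoxyphenyl)propan-2-yl]-4,5-dicyclohexyl-1,3,2-dioxaborolane F4. A second LiCHCl2/ZnCl2 insertion gives (4R,5R)-2-[(1S,2S)-3-(4-benzyloxy-3-methoxyphenyl)-1-chloro-2-methylpropyl]-4,5-dicyclohexyl-1,3,2-dioxaborolane F5, and MeMgBr gives (4R,5R)-2-[(2S,3S)-4-(4-benzyloxy-3-methoxyphenyl)-3-methylbutan-2-yl]-4,5-dicyclohexyl-1,3,2-dioxaborolane F6. LiCH2Cl (BrCH2Cl, n-BuLi) gives (4R,5R)-2-[(2R,3S)-4-(4-benzyloxy-3-methoxyphenyl)-2,3-dimethylbutyl]-4,5-dicyclohexyl-1,3,2-dioxaborolane F7, which is coupled with 21 under the conditions of step 10 to give 22.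

2. Step 10. Transmetalation of the β-branched primary alkyl pinacol boronate may be slow, so that protodeboronation, β-hydride elimination with chain walking and reduction of the aryl bromide compete. The fallback sets out from 12 and returns at 22, and turns the alkyl partner into an organozinc for a Negishi coupling. Oxidation (NaBO3·4H2O, THF/H2O) should give (2S,3S)-4-[4-(benzyloxy)-3-methoxyphenyl]-2,3-dimethylbutan-1-ol F8. Iodine, PPh3 and imidazole give 1-(benzyloxy)-4-[(2S,3S)-4-iodo-2,3-dimethylbutyl]-2-methoxybenzene F9. Zinc insertion (Zn dust, LiCl, THF) gives [(2S,3S)-4-(4-benzyloxy-3-methoxyphenyl)-2,3-dimethylbutyl]zinc iodide F10, which is coupled with 21 (Pd(OAc)2, SPhos, THF, 50 °C) to give 22.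

3. Step 8. Facial selectivity may be poor if a lithium chelate between the carbonyl oxygen and the aryloxy or methoxy oxygens competes with the open Felkin–Anh pathway, which would raise the share of the erythro alcohol; base-induced epimerisation at C8'' of the ketone is a second risk. The fallback sets out from 15 and returns at 20, bypasses the ketone and lets chelation work for the threo isomer. Reduction with i-Bu2AlH (CH2Cl2, −78 °C) should give (2S)-2-(4-bromo-2,6-dimethoxyphenoxy)propanal F11, used crude. F11 is precomplexed with MgBr2·OEt2 in CH2Cl2 at −78 °C and treated with 18; in the five-membered chelate the aryl group adds from the side of the C8'' hydrogen (Cram chelate model), which should give the (1S,2S) alcohol 20.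

Further compounds
F1 | step 4 | 2-[4-(benzyloxy)-3-methoxybenzyl]-1,3,6,2-dioxazaborocane | COc1cc(CB2OCCNCCO2)ccc1OCc1ccccc1
F2 | step 4 | (4R,5R)-2-[4-(benzyloxy)-3-methoxybenzyl]-4,5-dicyclohexyl-1,3,2-dioxaborolane | COc1cc(CB2O[C@H](C3CCCCC3)[C@@H](C3CCCCC3)O2)ccc1OCc1ccccc1
F3 | step 4 | (4R,5R)-2-[(1S)-2-(4-benzyloxy-3-methoxyphenyl)-1-chloroethyl]-4,5-dicyclohexyl-1,3,2-dioxaborolane | COc1cc(C[C@@H](Cl)B2O[C@H](C3CCCCC3)[C@@H](C3CCCCC3)O2)ccc1OCc1ccccc1
F4 | step 4 | (4R,5R)-2-[(2S)-1-(4-benzyloxy-3-methoxyphenyl)propan-2-yl]-4,5-dicyclohexyl-1,3,2-dioxaborolane | COc1cc(C[C@H](C)B2O[C@H](C3CCCCC3)[C@@H](C3CCCCC3)O2)ccc1OCc1ccccc1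
F5 | step 4 | (4R,5R)-2-[(1S,2S)-3-(4-benzyloxy-3-methoxyphenyl)-1-chloro-2-methylpropyl]-4,5-dicyclohexyl-1,3,2-dioxaborolane | COc1cc(C[C@H](C)[C@@H](Cl)B2O[C@H](C3CCCCC3)[C@@H](C3CCCCC3)O2)ccc1OCc1ccccc1
F6 | step 4 | (4R,5R)-2-[(2S,3S)-4-(4-benzyloxy-3-methoxyphenyl)-3-methylbutan-2-yl]-4,5-dicyclohexyl-1,3,2-dioxaborolane | COc1cc(C[C@H](C)[C@H](C)B2O[C@H](C3CCCCC3)[C@@H](C3CCCCC3)O2)ccc1OCc1ccccc1
F7 | step 4 | (4R,5R)-2-[(2R,3S)-4-(4-benzyloxy-3-methoxyphenyl)-2,3-dimethylbutyl]-4,5-dicyclohexyl-1,3,2-dioxaborolane | COc1cc(C[C@H](C)[C@H](C)CB2O[C@H](C3CCCCC3)[C@@H](C3CCCCC3)O2)ccc1OCc1ccccc1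
F8 | step 10 | (2S,3S)-4-[4-(benzyloxy)-3-methoxyphenyl]-2,3-dimethylbutan-1-ol | COc1cc(C[C@H](C)[C@H](C)CO)ccc1OCc1ccccc1
F9 | step 10 | 1-(benzyloxy)-4-[(2S,3S)-4-iodo-2,3-dimethylbutyl]-2-methoxybenzene | COc1cc(C[C@H](C)[C@H](C)CI)ccc1OCc1ccccc1
F10 | step 10 | [(2S,3S)-4-(4-benzyloxy-3-methoxyphenyl)-2,3-dimethylbutyl]zinc iodide | COc1cc(C[C@H](C)[C@H](C)C[Zn]I)ccc1OCc1ccccc1
F11 | step 8 | (2S)-2-(4-bromo-2,6-dimethoxyphenoxy)propanal | C[C@H](Oc1c(OC)cc(Br)cc1OC)C=O
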